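**Retrosynthetic overview**
- Open the 15-membered ring at the ring A–C1 bond: a Pd-catalysed ring-opening arylation of a cyclopropanol (masked C1–C3 homoenolate) by the ring A aryl bromide closes the macrocycle last and unveils the C3 ketone.
- Diaryl ether C–O: Ullmann coupling of 4-bromo-2-iodoanisole (ring A) with a ring B resorcinol-type diol, selective for C–I over C–Br and for the less hindered OH.
- Ring B–C7: B-alkyl Suzuki coupling of a ring B bromide (from resorcinol by C2 oxygenation, methylation, bromination) with a silyl-protected 1-(but-3-enyl)cyclopropanol (Kulinkovich on methyl pent-4-enoate).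
- Ring order: both arenes are bought in; the sacrificial cyclopropane is made first and the macrocycle last.

Assumption: juglanin A has no stereogenic centre and the SMILES carries no stereodescriptors, so the macrocycle is treated as conformationally mobile and there is no stereochemistry to set.

**Ring B fragment**

Step 1
Reactants: 1, resorcinol (benzene-1,3-diol)
Product: 2, 1,3-bis(methoxymethoxy)benzene
Conditions: MOMCl, i-Pr2NEt, CH2Cl2, 0 °C to rt
Reagents that add atoms: chloromethyl methyl ether, COCCl
Why: Double O-alkylation (MOM protection) caps both phenols with the groups that direct the next lithiation.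

Step 2
Reactants: 2, 1,3-bis(methoxymethoxy)benzene
Product: 3, 2,6-bis(methoxymethoxy)phenol
Conditions: n-BuLi, THF, 0 °C to rt; B(OMe)3, −78 °C to rt; then H2O2, aq. NaOH, 0 °C
Reagents that add atoms: hydrogen peroxide, OO
Why: Directed ortho-metalation at the position flanked by two OMOM groups, then borylation and oxidation, installs the central oxygen.

Step 3
Reactants: 3, 2,6-bis(methoxymethoxy)phenol
Product: 4, 2-methoxy-1,3-bis(methoxymethoxy)benzene
Conditions: MeI, K2CO3, DMF, rt
Reagents that add atoms: iodomethane, CI
Why: Williamson O-methylation of the only free phenol fixes the central OMe of ring B.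

Step 4
Reactants: 4, 2-methoxy-1,3-bis(methoxymethoxy)benzene
Product: 5, 1-bromo-3-methoxy-2,4-bis(methoxymethoxy)benzene
Conditions: NBS (1.0 equiv), MeCN, 0 °C
Reagents that add atoms: N-bromosuccinimide, O=C1CCC(=O)N1Br
Why: Electrophilic aromatic bromination goes para to one OMOM and ortho to the other, and the two such positions are equivalent by symmetry, so one monobromide results.

**Chain fragment**

Step 5
Reactants: 6, methyl pent-4-enoate
Product: 7, 1-(but-3-en-1-yl)cyclopropan-1-ol
Conditions: EtMgBr (2.5 equiv, slow addition), Ti(Oi-Pr)4 (0.3 equiv), Et2O/THF, rt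
Reagents that add atoms: ethylmagnesium bromide, CC[Mg]Br
Why: Kulinkovich cyclopropanation; the ethylene-derived titanacyclopropane adds twice to the ester faster than it exchanges with the remote terminal alkene.

Step 6
Reactants: 7, 1-(but-3-en-1-yl)cyclopropan-1-ol
Product: 8, tert-butyl{[1-(but-3-en-1-yl)cyclopropyl]oxy}dimethylsilane
Conditions: TBSOTf, 2,6-lutidine, CH2Cl2, 0 °C
Reagents that add atoms: tert-butyldimethylsilyl triflate, CC(C)(C)[Si](C)(C)OS(=O)(=O)C(F)(F)F
Why: Silyl protection keeps the cyclopropanol from ring-opening under the Pd and Cu conditions of steps 7 and 11.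

**Assembly**

Step 7
Reactants: 5, 1-bromo-3-methoxy-2,4-bis(methoxymethoxy)benzene; 8, tert-butyl{[1-(but-3-en-1-yl)cyclopropyl]oxy}dimethylsilane
Product: 9, tert-butyl[(1-{4-[3-methoxy-2,4-bis(methoxymethoxy)phenyl]butyl}cyclopropyl)oxy]dimethylsilane
Conditions: 8, 9-BBN, THF, rt; then 5, Pd(OAc)2 (5 mol%), SPhos (10 mol%), K3PO4·H2O, THF, 65 °C
Reagents that add atoms: none
Why: Anti-Markovnikov hydroboration followed by B-alkyl Suzuki–Miyaura coupling forms the ring B–C7 bond; MOM ethers and the silyl cyclopropyl ether are inert.

Step 8
Reactants: 9, tert-butyl[(1-{4-[3-methoxy-2,4-bis(methoxymethoxy)phenyl]butyl}cyclopropyl)oxy]dimethylsilane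
Product: 10, 4-(4-{1-[(tert-butyldimethylsilyl)oxy]cyclopropyl}butyl)-2-methoxybenzene-1,3-diol
Conditions: TMSOTf, 2,2′-bipyridyl, MeCN, 0 °C to rt; then H2O
Reagents that add atoms: none
Why: Mild non-protic Lewis-acid cleavage of aryl MOM acetals (acetal deprotection) frees both phenols while the alkyl TBS ether and cyclopropane should survive.

**Ring A fragment**

Step 9
Reactants: 11, 4-bromophenol
Product: 12, 4-bromo-2-iodophenol
Conditions: NIS (1.05 equiv), TsOH·H2O (10 mol%), MeCN, rt
Reagents that add atoms: N-iodosuccinimide, O=C1CCC(=O)N1I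
Why: Electrophilic aromatic iodination goes ortho to OH because the para position is blocked by bromine.

Step 10
Reactants: 12, 4-bromo-2-iodophenol
Product: 13, 4-bromo-2-iodo-1-methoxybenzene
Conditions: MeI, K2CO3, acetone, reflux
Reagents that add atoms: iodomethane, CI
Why: Williamson O-methylation gives the ring A methyl ether with iodine ortho and bromine para to OMe.

**Union and ring closure**

Step 11
Reactants: 10, 4-(4-{1-[(tert-butyldimethylsilyl)oxy]cyclopropyl}butyl)-2-methoxybenzene-1,3-diol (1.2 equiv); 13, 4-bromo-2-iodo-1-methoxybenzene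
Product: 14, 3-(5-bromo-2-methoxyphenoxy)-6-(4-{1-[(tert-butyldimethylsilyl)oxy]cyclopropyl}butyl)-2-methoxyphenol
Conditions: CuI (10 mol%), N,N-dimethylglycine·HCl (30 mol%), Cs2CO3, 1,4-dioxane, 90 °C
Reagents that add atoms: none
Why: Ullmann-type Cu-catalysed C–O coupling; C–I reacts well before C–Br at 90 °C, and the OH flanked by OMe and H should couple much faster than the OH flanked by OMe and the alkyl chain, especially with an ortho-substituted aryl iodide.

Step 12
Reactants: 14, 3-(5-bromo-2-methoxyphenoxy)-6-(4-{1-[(tert-butyldimethylsilyl)oxy]cyclopropyl}butyl)-2-methoxyphenol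
Product: 15, juglanin A (achiral 15-membered meta,para-cyclophane: 1,7-diarylheptan-3-one with ring A 4-OMe/3-O-aryl and ring B 2-OH/3-OMe/4-O-aryl)
Conditions: TBAF, THF, 0 °C to rt (one pot); then syringe-pump addition to Pd(OAc)2 (10 mol%), XPhos (20 mol%), Cs2CO3, PhMe, 80 °C, final 2 mM
Reagents that add atoms: none
Why: Proposed new method: a macrocyclising Pd-catalysed ring-opening arylation of a cyclopropanol, in which fluoride frees the cyclopropanol, Pd(0)/XPhos inserts into the ring A C–Br bond, the cyclopropoxide binds Pd and strain-driven β-carbon elimination gives a tethered Pd homoenolate, and C(sp2)–C(sp3) reductive elimination forms the ring A–C1 bond, the macrocycle and the C3 ketone together (no stereocentre is created); the closest known reactions are the intermolecular Pd-catalysed cyclopropanol/aryl halide cross-coupling to β-aryl ketones and B-alkyl Suzuki macrocyclisations.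

**Compound list**
1 | resorcinol | Oc1cccc(O)c1 | starting material
2 | 1,3-bis(methoxymethoxy)benzene | COCOc1cccc(OCOC)c1 | intermediate
3 | 2,6-bis(methoxymethoxy)phenol | COCOc1cccc(OCOC)c1O | intermediate
4 | 2-methoxy-1,3-bis(methoxymethoxy)benzene | COCOc1cccc(OCOC)c1OC | intermediate
5 | 1-bromo-3-methoxy-2,4-bis(methoxymethoxy)benzene | COCOc1ccc(Br)c(OCOC)c1OC | intermediate
6 | methyl pent-4-enoate | C=CCCC(=O)OC | starting material
7 | 1-(but-3-en-1-yl)cyclopropan-1-ol | C=CCCC1(O)CC1 | intermediate
8 | tert-butyl{[1-(but-3-en-1-yl)cyclopropyl]oxy}dimethylsilane | C=CCCC1(CC1)O[Si](C)(C)C(C)(C)C | intermediate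
9 | tert-butyl[(1-{4-[3-methoxy-2,4-bis(methoxymethoxy)phenyl]butyl}cyclopropyl)oxy]dimethylsilane | COCOc1ccc(CCCCC2(CC2)O[Si](C)(C)C(C)(C)C)c(OCOC)c1OC | intermediate
10 | 4-(4-{1-[(tert-butyldimethylsilyl)oxy]cyclopropyl}butyl)-2-methoxybenzene-1,3-diol | COc1c(O)ccc(CCCCC2(CC2)O[Si](C)(C)C(C)(C)C)c1O | intermediate
11 | 4-bromophenol | Oc1ccc(Br)cc1 | starting material
12 | 4-bromo-2-iodophenol | Oc1ccc(Br)cc1I | intermediate
13 | 4-bromo-2-iodo-1-methoxybenzene | COc1ccc(Br)cc1I | intermediate
14 | 3-(5-bromo-2-methoxyphenoxy)-6-(4-{1-[(tert-butyldimethylsilyl)oxy]cyclopropyl}butyl)-2-methoxyphenol | COc1ccc(Br)cc1Oc1ccc(CCCCC2(CC2)O[Si](C)(C)C(C)(C)C)c(O)c1OC | intermediate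
15 | juglanin A | COc1ccc2cc1Oc1ccc(c(O)c1OC)CCCCC(=O)CC2 | target

**Totals**
Total steps: 12.
Longest linear sequence: 8 (steps 1, 2, 3, 4, 7, 8, 11, 12 from resorcinol).

**Three steps most likely to fail**
- Step 12 (proposed new macrocyclisation): the risks are β-hydride elimination of the Pd homoenolate to a vinyl ketone with hydrodebromination, oligomerisation, and ring strain. Fallback (known chemistry, different ring closure): desilylate 10 and run the known intermolecular Pd-catalysed cyclopropanol ring-opening arylation with 2-bromo-4-iodoanisole (C–I selective; from 2-bromophenol by para-iodination and O-methylation). This gives 1-(3-bromo-4-methoxyphenyl)-7-(2,4-dihydroxy-3-methoxyphenyl)heptan-3-one, which is closed by intramolecular Ullmann diaryl ether formation (CuO, K2CO3, pyridine, high dilution), the established macrocyclisation for this natural product class.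
- Step 11 (selective Ullmann): the risks are arylation of the hindered OH, bis-arylation, and reaction at C–Br. Fallback: arylate before the chain is installed. Deprotect 4 to symmetric 2-methoxyresorcinol and mono-arylate it with 4-chloro-2-iodoanisole, so symmetry removes the regiochemical question. Then brominate ortho to the remaining OH (t-BuNH2/Br2, −78 °C), attach 8 by B-alkyl Suzuki (C–Br over C–Cl), and close on the aryl chloride.
- Step 7 (B-alkyl Suzuki on a hindered, electron-rich bromide): the risks are slow oxidative addition and protodeboronation. Fallback: make the ring B–C7 bond as sp2–sp. Iodinate 4 by directed ortho-metalation (n-BuLi; I2), Sonogashira-couple with the TBS ether of 1-(but-3-yn-1-yl)cyclopropan-1-ol (Kulinkovich on methyl pent-4-ynoate), then saturate the alkyne with H2, Pd/C.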